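The numbers in the tables are simulated for substances that don't exist, and the scatter is random.

The ratio I carried was the kept share: the [E] standing at a given time over the E formed up to then, with formation at one even rate and E lost first-order with constant k. The gross rate cancels from that ratio, which leaves (1 − e^(−kt))/(kt).

| flask | Z | J | time |
|---|---|---|---|
| autumn | 0.600 M | 0.00120 M |  |
| midnight | 0.240 M | 0.00120 M |  |
| winter | 0.300 M | 0.00120 M |  |
| summer | 1.80 M | 0.00240 M | 38 h |

| autumn run: time / h | autumn run: [E] / M | midnight run: time / h | midnight run: [E] / M | winter run: time / h | winter run: [E] / M |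
|---|---|---|---|---|---|
| 6.3 | 0.070 | 6.3 | 0.070 | 6.3 | 0.076 |
| 13 | 0.133 | 13 | 0.131 | 13 | 0.140 |
| 19 | 0.182 | 19 | 0.149 | 19 | 0.175 |
| 25 | 0.229 | 25 | 0.151 | 25 | 0.190 |
| 32 | 0.271 | 32 | 0.141 | 32 | 0.171 |
| 38 | 0.296 | 38 | 0.117 | 38 | 0.159 |

(each reading ± 0.003 M)

1. reaction order in [Z] at the outset, round the charge of the autumn run, defined at two percent of the Z turned into E (one fixed amount of E, the same in the runs compared)
2. E in the summer run at 38 h, as a share of the Z charged

- Overall: Z -> E, with J as catalyst.
- Constant volume, constant temperature.
- Readings of a species count what is bound in complexes too.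
- An order is taken over about fifteen percent of the charge, up and down.

[E] falls late in the midnight run. Taking its Z as used up by 38 h, I divided the charge less the last reading, 0.123 M, by the area under its curve, 266 M·min, and read k = 0.0278 h⁻¹. Over 38 h the kept share came to 0.618.

For the summer run I set a bracket. From above, the whole charge formed evenly over 38 h keeps 61.8% of it. From below, the autumn reading of 0.296 M over the kept share means a gross rate of 0.0126 M h⁻¹. Doubled with [J] and held for 38 h, that rate keeps 32.9% of the charge. This floor supposes the rate proportional to [J], which the autumn, midnight and winter runs leave untested, being charged alike with 0.00120 M of J, and it carries the autumn rate over to a charge of 1.80 M. For the order I had a chord, winter against autumn at 13 h, reading −0.0740, and I took it as an upper edge.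

The forecast gave 24%, from 16% to 33%, “assuming rate proportional to J”, which stands below my floor. Its order was −0.15, from −0.4 to 0.08.

The flask gave 65.1% and an order of −0.36.

    J + Z ⇌ JZ, settled at all times (3.450 M⁻¹)
    JZ + J → E + 2 J (57240 M⁻¹ h⁻¹)
    J + Rx → Ez
    E → Qi (0.02646 h⁻¹)

Where the same amount of E had been made, the rate in the winter run stood at 1.1 times that of the autumn run, from 0.011 M h⁻¹ to 0.013 M h⁻¹, with the lower charge the faster. The summer result lies above my bracket. Divided by the kept share, with k as I read it in the midnight run, its 65.1% stands for 105% of the charge formed, more than the charge holds, so even formation over the 38 h does not fit the summer run.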